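**Plan**

- The retrosynthesis cuts one bond between the two rings: the bond from the ester oxygen to C4 of ring B (the heptylsalicylic acid ring). The acyl carbon C7' stays on ring A (the orsellinoyl ring).
- This cut is possible because C4 of ring B lies between C3–H and C5–H and is open, whereas C7' of ring A is walled in by the C2' oxygen and the C6' methyl group. The carboxylate oxygen that is arylated sits outside that pocket.
- Ring B is cut further at C1–CO2H and C2–heptyl (aryne carbolithiation and carboxylation of protected 3-fluorophenol) and at C4–B (sterically directed C–H borylation).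
- Forward: ring B boronic acid is built in steps 1–6, ring A acid is made from methyl orsellinate in steps 7–8, the two arenes are joined through the depside C–O bond in step 9, and acid removes all protecting groups in step 10. No ring is formed anywhere.
- The target has no stereocentre, so no stereocontrol is needed.

Key step: step 9

Remark: heptyllithium is prepared as a titrated stock solution in a step of its own, and the copper salt of step 9 is taken to be turned over by air.

**Route**

Step 1
Reactants: 1 3-fluorophenol
Product: 2 1-fluoro-3-(methoxymethoxy)benzene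
Conditions: NaH (1.2 equiv), MOMCl (1.2 equiv), DMF, 0 °C to rt
Reagents that add atoms: chloromethyl methyl ether, COCCl
Why: Williamson-type O-alkylation of the sodium phenoxide with the reactive chloromethyl ether should install a methoxymethyl ether that tolerates organolithium reagents and directs the later ortho-lithiation.

Step 2
Reactants: 3 1-bromoheptane
Product: 4 heptyllithium (titrated solution in diethyl ether, used directly)
Conditions: Li (2.2 equiv, about 1% Na), Et2O, −10 °C, argon
Reagents that add atoms: lithium, [Li]
Why: Reductive lithiation of a primary alkyl bromide with lithium metal in ether is the standard preparation of a primary alkyllithium, and the low temperature limits Wurtz coupling.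

Step 3
Reactants: 2 1-fluoro-3-(methoxymethoxy)benzene; 4 heptyllithium
Product: 8 2-heptyl-6-(methoxymethoxy)benzoic acid, via 2-fluoro-6-(methoxymethoxy)phenyllithium 5 (not isolated), via 3-(methoxymethoxy)benzyne 6 (not isolated), via 2-heptyl-6-(methoxymethoxy)phenyllithium 7 (not isolated)
Conditions: 2 added slowly to 4 (2.3 equiv), THF/Et2O, −78 °C to −10 °C; then dry CO2, −78 °C to rt; then cold 1 M HCl to pH 3
Reagents that add atoms: carbon dioxide, O=C=O
Why: Directed ortho-lithiation between fluorine and the acetal oxygen, loss of LiF to the aryne, carbolithiation by heptyllithium at the aryne carbon remote from oxygen (which places lithium next to the methoxymethoxy group, where induction and chelation stabilise it) and carboxylation should give the 1,2,3-trisubstituted arene in one flask, an aryne route well known for 6-alkylsalicylic acids.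

Step 4
Reactants: 8 2-heptyl-6-(methoxymethoxy)benzoic acid
Product: 9 tert-butyl 2-heptyl-6-(methoxymethoxy)benzoate
Conditions: Me2NCH(OtBu)2 (4 equiv), toluene, 80 °C
Reagents that add atoms: N,N-dimethylformamide di-tert-butyl acetal, CN(C)C(OC(C)(C)C)OC(C)(C)C
Why: Esterification with a formamide acetal is an O-alkylation of the carboxylate under neutral conditions, so the two ortho substituents that block attack at the carbonyl carbon and the acid-labile acetal should not interfere.

Step 5
Reactants: 9 tert-butyl 2-heptyl-6-(methoxymethoxy)benzoate; 10 bis(pinacolato)diboron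
Product: 11 tert-butyl 2-heptyl-6-(methoxymethoxy)-4-(4,4,5,5-tetramethyl-1,3,2-dioxaborolan-2-yl)benzoate
Conditions: [Ir(OMe)(cod)]2 (1.5 mol %), 4,4'-di-tert-butyl-2,2'-bipyridine (3 mol %), 10 (1.0 equiv), THF, 80 °C
Reagents that add atoms: none
Why: Iridium-catalysed aromatic C–H borylation with a bipyridine ligand is governed by sterics, and in this 1,2,3-trisubstituted arene only C4–H has no ortho substituent, so boron should enter para to the ester.

Step 6
Reactants: 11 tert-butyl 2-heptyl-6-(methoxymethoxy)-4-(4,4,5,5-tetramethyl-1,3,2-dioxaborolan-2-yl)benzoate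
Product: 12 [4-(tert-butoxycarbonyl)-3-heptyl-5-(methoxymethoxy)phenyl]boronic acid
Conditions: NaIO4 (3 equiv), NH4OAc (3 equiv), acetone/H2O, rt
Reagents that add atoms: water, O
Why: Periodate glycol cleavage of the pinacol released in the hydrolysis equilibrium should drive the boronate ester to the free boronic acid at near-neutral pH, which the acetal and the tert-butyl ester tolerate.

Step 7
Reactants: 13 methyl 2,4-dihydroxy-6-methylbenzoate (methyl orsellinate)
Product: 14 methyl 2,4-bis(methoxymethoxy)-6-methylbenzoate
Conditions: NaH (2.6 equiv), MOMCl (2.6 equiv), DMF, 0 °C to rt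
Reagents that add atoms: chloromethyl methyl ether, COCCl
Why: Double Williamson-type O-alkylation, in which NaH in a dipolar aprotic solvent breaks the hydrogen bond of the C2' hydroxyl to the ester so that both phenols should be etherified.

Step 8
Reactants: 14 methyl 2,4-bis(methoxymethoxy)-6-methylbenzoate
Product: 15 2,4-bis(methoxymethoxy)-6-methylbenzoic acid
Conditions: KOH (10 equiv), DMSO/H2O, 90 °C; then 1 M HCl, 0 °C, to pH 4
Reagents that add atoms: potassium hydroxide, [K+].[OH-]
Why: Saponification of a methyl ester flanked by two ortho substituents is slow but should proceed with hydroxide in hot aqueous DMSO, the methoxymethyl ethers being stable to base and to brief cold acidification.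

Step 9
Reactants: 15 2,4-bis(methoxymethoxy)-6-methylbenzoic acid; 12 [4-(tert-butoxycarbonyl)-3-heptyl-5-(methoxymethoxy)phenyl]boronic acid
Product: 16 tert-butyl 4-{[2,4-bis(methoxymethoxy)-6-methylbenzoyl]oxy}-2-heptyl-6-(methoxymethoxy)benzoate
Conditions: 15 (2 equiv), Cu(OTf)2 (0.5 equiv), pyridine (4 equiv), 4 Å molecular sieves, CH2Cl2, dry air, 35 °C; 12 (1 equiv) added in portions
Reagents that add atoms: none
Why: This is a Chan–Lam oxidative C–O coupling in which the carboxylate of 15 binds divalent copper, the aryl group of 12 transmetalates from boron, oxidation gives a trivalent aryl copper carboxylate, and C–O reductive elimination releases ester 16 while air returns monovalent copper to the divalent state. The closest known reaction is the copper-mediated O-arylation of benzoic acids with arylboronic acids to give phenolic esters. No ring closes and no stereocentre is formed. Because the new bond is made at oxygen and not at the carbonyl carbon, the C2' ether and C6' methyl group that block addition to the acyl carbon of ring A are not in the way, and the site on ring B is fixed by the position of boron at C4 between C3–H and C5–H. The step needs chemoselectivity for carboxylate arylation over protodeboronation, oxidation to the phenol and biaryl homocoupling, which an acetate-free copper salt (no second carboxylate competes for the aryl group), the acid in excess, molecular sieves and portionwise addition of 12 should secure. Pyridine buffers the triflic acid that is released, so the methoxymethyl ethers and the tert-butyl ester should persist.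

Step 10
Reactants: 16 tert-butyl 4-{[2,4-bis(methoxymethoxy)-6-methylbenzoyl]oxy}-2-heptyl-6-(methoxymethoxy)benzoate
Product: 17 4-[(2,4-dihydroxy-6-methylbenzoyl)oxy]-2-heptyl-6-hydroxybenzoic acid
Conditions: TFA/CH2Cl2 (1:3), H2O (10 equiv), high dilution, 0 °C to rt
Reagents that add atoms: none
Why: Acidolysis should cleave the three methoxymethyl acetals through oxocarbenium ions that water captures as formaldehyde and methanol and should fragment the tert-butyl ester by alkyl–oxygen cleavage to isobutene, while the aryl ester, whose acyl carbon is shielded and which has no easy acid cleavage pathway, is expected to remain.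

**Compound list**

1 | 3-fluorophenol | Oc1cccc(F)c1 | starting material
2 | 1-fluoro-3-(methoxymethoxy)benzene | COCOc1cccc(F)c1 | intermediate
3 | 1-bromoheptane | CCCCCCCBr | starting material
4 | heptyllithium | [Li]CCCCCCC | intermediate
5 | 2-fluoro-6-(methoxymethoxy)phenyllithium | [Li]c1c(F)cccc1OCOC | intermediate (not isolated)
6 | 3-(methoxymethoxy)benzyne | COCOC1=CC=CC#C1 | intermediate (not isolated)
7 | 2-heptyl-6-(methoxymethoxy)phenyllithium | CCCCCCCc1cccc(OCOC)c1[Li] | intermediate (not isolated)
8 | 2-heptyl-6-(methoxymethoxy)benzoic acid | CCCCCCCc1cccc(OCOC)c1C(=O)O | intermediate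
9 | tert-butyl 2-heptyl-6-(methoxymethoxy)benzoate | CCCCCCCc1cccc(OCOC)c1C(=O)OC(C)(C)C | intermediate
10 | bis(pinacolato)diboron | CC1(C)OB(B2OC(C)(C)C(C)(C)O2)OC1(C)C | starting material
11 | tert-butyl 2-heptyl-6-(methoxymethoxy)-4-(4,4,5,5-tetramethyl-1,3,2-dioxaborolan-2-yl)benzoate | CCCCCCCc1cc(B2OC(C)(C)C(C)(C)O2)cc(OCOC)c1C(=O)OC(C)(C)C | intermediate
12 | [4-(tert-butoxycarbonyl)-3-heptyl-5-(methoxymethoxy)phenyl]boronic acid | CCCCCCCc1cc(B(O)O)cc(OCOC)c1C(=O)OC(C)(C)C | intermediate
13 | methyl 2,4-dihydroxy-6-methylbenzoate | Cc1cc(O)cc(O)c1C(=O)OC | starting material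
14 | methyl 2,4-bis(methoxymethoxy)-6-methylbenzoate | COCOc1cc(C)c(C(=O)OC)c(OCOC)c1 | intermediate
15 | 2,4-bis(methoxymethoxy)-6-methylbenzoic acid | COCOc1cc(C)c(C(=O)O)c(OCOC)c1 | intermediate
16 | tert-butyl 4-{[2,4-bis(methoxymethoxy)-6-methylbenzoyl]oxy}-2-heptyl-6-(methoxymethoxy)benzoate | CCCCCCCc1cc(OC(=O)c2c(C)cc(OCOC)cc2OCOC)cc(OCOC)c1C(=O)OC(C)(C)C | intermediate
17 | 4-[(2,4-dihydroxy-6-methylbenzoyl)oxy]-2-heptyl-6-hydroxybenzoic acid | CCCCCCCc1cc(OC(=O)c2c(C)cc(O)cc2O)cc(O)c1C(=O)O | target

**Step count and risks**

Total step count: 10. Longest linear sequence: 7 steps (steps 1, 3, 4, 5, 6, 9, 10).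

Steps most likely to fail:

1. Step 9. The arylboron partner may be used up by protodeboronation, oxidation to the phenol or homocoupling faster than the electron-poor aryl group transmetalates and couples with the weakly nucleophilic carboxylate. The fallback sets out from 12 and 15 and comes back to the route at 16. Boronic acid 12 would be oxidised with H2O2 and NaOH in THF at 0 °C to tert-butyl 2-heptyl-4-hydroxy-6-(methoxymethoxy)benzoate F1. This phenol would then be acylated with acid 15 by a carbodiimide esterification (DCC, catalytic DMAP, CH2Cl2), the classical way to join depside halves, to give 16.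

2. Step 10. During acidolysis the electron-rich ring A, once its phenols are free, may capture the formaldehyde, methoxymethyl and tert-butyl cations that are released, leading to ring alkylation or methylene bridging. The fallback sets out from 13 and 12 and comes back to the route at 17.
   - Methyl orsellinate 13 would be benzylated (benzyl bromide, K2CO3, DMF) to methyl 2,4-bis(benzyloxy)-6-methylbenzoate F2.
   - F2 would be saponified (KOH, DMSO/H2O) to 2,4-bis(benzyloxy)-6-methylbenzoic acid F3.
   - F3 would be coupled with 12 under the conditions of step 9 to tert-butyl 4-{[2,4-bis(benzyloxy)-6-methylbenzoyl]oxy}-2-heptyl-6-(methoxymethoxy)benzoate F4.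
   - TFA in wet CH2Cl2 would then remove only the tert-butyl ester and the single acetal of ring B while ring A still carries its ethers, giving 4-{[2,4-bis(benzyloxy)-6-methylbenzoyl]oxy}-2-heptyl-6-hydroxybenzoic acid F5.
   - Hydrogenolysis (H2, Pd/C (palladium on carbon), ethyl acetate) would finally release 17 under neutral conditions.

3. Step 3. The aryne may be intercepted by the aryllithium species instead of heptyllithium (biaryl formation), or LiF loss may be incomplete before carboxylation, and surplus heptyllithium is carboxylated to an acid that must be separated. The fallback sets out from 2 and 4 and comes back to the route at 8. Fluoride 2 would be lithiated with 4 (1.05 equiv) in THF and held at −78 °C so that no aryne forms, then carboxylated to 2-fluoro-6-(methoxymethoxy)benzoic acid F6. The ortho fluorine of its lithium carboxylate would then be displaced by 4 (2.2 equiv, THF, −78 °C to 0 °C) in a carboxylate-directed nucleophilic aromatic substitution, giving 8.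

**Further compounds**

F1 | step 9 | tert-butyl 2-heptyl-4-hydroxy-6-(methoxymethoxy)benzoate | CCCCCCCc1cc(O)cc(OCOC)c1C(=O)OC(C)(C)C
F2 | step 10 | methyl 2,4-bis(benzyloxy)-6-methylbenzoate | COC(=O)c1c(C)cc(OCc2ccccc2)cc1OCc1ccccc1
F3 | step 10 | 2,4-bis(benzyloxy)-6-methylbenzoic acid | Cc1cc(OCc2ccccc2)cc(OCc2ccccc2)c1C(=O)O
F4 | step 10 | tert-butyl 4-{[2,4-bis(benzyloxy)-6-methylbenzoyl]oxy}-2-heptyl-6-(methoxymethoxy)benzoate | CCCCCCCc1cc(OC(=O)c2c(C)cc(OCc3ccccc3)cc2OCc2ccccc2)cc(OCOC)c1C(=O)OC(C)(C)C
F5 | step 10 | 4-{[2,4-bis(benzyloxy)-6-methylbenzoyl]oxy}-2-heptyl-6-hydroxybenzoic acid | CCCCCCCc1cc(OC(=O)c2c(C)cc(OCc3ccccc3)cc2OCc2ccccc2)cc(O)c1C(=O)O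
F6 | step 3 | 2-fluoro-6-(methoxymethoxy)benzoic acid | COCOc1cccc(F)c1C(=O)O
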